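1. Numbering: in ring A, C1 carries the (R)-quaternary carbon, C3 the ether oxygen and C4 the hydroxyl; ring B is the 5-alkylbenzene-1,2,3-triol unit whose outer oxygen is the ether oxygen.
2. Retrosynthesis first removes the two ring B MOM ethers, then cuts C2–C3 and C5–C6 of ring A. This works because C3–C4–C5 of ring A is the OCH2–C(=O)–CH3 triad of a ring B aryloxyacetone and C2–C1–C6 is a malondialdehyde triad carrying the quaternary carbon at C1, so the diaryl ether needs no aryl C–O coupling.
3. Further cuts: the O–CH2 bond to chloroacetone, the outer C–O bond of ring B (ortho-lithiation, borylation, oxidation), and the two corresponding ring bonds of ring B (mirror-image enaminal plus (methoxymethoxy)acetone).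
4. Forward: farnesol → allylic phosphate; one batch of a silylalkynylalane then serves both antipodes of one enaminal (SN2′ alkynylation, desilylation, anti-Markovnikov hydration, aminomethylenation).
5. Ring B is built first from the (S)-enaminal, then oxygenated and O-alkylated; ring A is built last, on the oxygen of ring B, from the (R)-enaminal; mild acid then frees the catechol.
6. Stereochemistry: both quaternary centres are set by ligand-controlled copper-catalysed SN2′ alkynylation ((R) for ring A, (S) for ring B, from the two ligand antipodes); they bear no hydrogen and are not touched again; the E-olefins come from farnesol.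

Key step: step 16

Assumption: the chiral ligand is a 4,5-diphenylimidazolinium salt with an N-(2-sulfonatophenyl) and an N′-(2,6-dialkylphenyl) group, used as either antipode. The (S,S) antipode is taken to give the (R)-enyne; if the sense of induction is the reverse, the two antipodes are exchanged between steps 3 and 4.
Remark: the enaminals are drawn with the amino group trans to the quaternary carbon; the push–pull double bond isomerises easily and its geometry has no bearing on the annulations.

**Step 1**
Reactants: 1 (2E,6E)-farnesol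
Product: 2 diethyl (2E,6E)-farnesyl phosphate
Conditions: ClP(O)(OEt)2, Et3N, DMAP (cat.), CH2Cl2, 0 °C → rt
Reagents that add atoms: diethyl chlorophosphate, CCOP(=O)(Cl)OCC
Why: Phosphorylation of a primary allylic alcohol with a chlorophosphate under amine base is routine and installs, without allylic transposition, the leaving group that copper-catalysed SN2′ substitution requires.

**Step 2**
Reactants: 3 trimethylsilylacetylene
Product: 4 diisobutyl[(trimethylsilyl)ethynyl]aluminium, kept as a titrated stock solution in hexanes for steps 3 and 4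
Conditions: i-Bu2AlH, Et3N (cat.), hexanes, 22 °C, under argon
Reagents that add atoms: diisobutylaluminium hydride, CC(C)C[AlH]CC(C)C
Why: Amine-catalysed deprotonative alumination of a terminal alkyne by i-Bu2AlH, with loss of dihydrogen, gives the alkynylalane in preference to hydroalumination of the triple bond, and a single batch supplies both antipodal alkynylations.

**Step 3**
Reactants: 2 diethyl (2E,6E)-farnesyl phosphate; 4 diisobutyl[(trimethylsilyl)ethynyl]aluminium
Product: 5 trimethyl[(3R,6E)-3-ethenyl-3,7,11-trimethyldodeca-6,10-dien-1-yn-1-yl]silane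
Conditions: 4 (hexane solution), CuCl2·2H2O (cat.), (S,S)-imidazolinium sulfonate (cat.), THF, −30 °C; aq. potassium sodium tartrate
Reagents that add atoms: none
Why: The sulfonate-bridged copper–carbene complex formed in the flask (divalent copper is reduced by the alane to monovalent copper) delivers the alkynyl group of 4 SN2′ to the methyl-bearing carbon of the E-allylic phosphate, the ligand antipode choosing the olefin face and so setting the (R) quaternary centre (enantioselective copper-catalysed allylic substitution).

**Step 4**
Reactants: 2 diethyl (2E,6E)-farnesyl phosphate; 4 diisobutyl[(trimethylsilyl)ethynyl]aluminium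
Product: 6 trimethyl[(3S,6E)-3-ethenyl-3,7,11-trimethyldodeca-6,10-dien-1-yn-1-yl]silane
Conditions: 4 (hexane solution), CuCl2·2H2O (cat.), (R,R)-imidazolinium sulfonate (cat.), THF, −30 °C; aq. potassium sodium tartrate
Reagents that add atoms: none
Why: The same enantioselective copper-catalysed allylic substitution under the mirror-image ligand should attack the opposite olefin face and set the (S) quaternary centre.

**Step 5**
Reactants: 5 (R)-silyl enyne
Product: 7 (3R,6E)-3-ethenyl-3,7,11-trimethyldodeca-6,10-dien-1-yne
Conditions: K2CO3 (cat.), MeOH, rt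
Reagents that add atoms: none
Why: Base-catalysed methanolysis of the alkynyl C–Si bond (protodesilylation) is mild and cannot isomerise the enyne, because the propargylic carbon carries no hydrogen.

**Step 6**
Reactants: 6 (S)-silyl enyne
Product: 8 (3S,6E)-3-ethenyl-3,7,11-trimethyldodeca-6,10-dien-1-yne
Conditions: K2CO3 (cat.), MeOH, rt
Reagents that add atoms: none
Why: The same protodesilylation applies unchanged to the mirror-image enyne.

**Step 7**
Reactants: 7 (R)-enyne
Product: 9 (3S,6E)-3-ethenyl-3,7,11-trimethyldodeca-6,10-dienal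
Conditions: RuCpCl(dppm) (cat.), i-PrOH/H2O, 100 °C (dppm = bis(diphenylphosphino)methane)
Reagents that add atoms: water, O
Why: Ruthenium-vinylidene-mediated anti-Markovnikov hydration of a terminal alkyne gives the aldehyde directly, the vinylidene forming only at the C≡C–H unit so that the olefins and the quaternary centre are spared (the descriptor becomes S only because the CIP ranking of the substituents changes).

**Step 8**
Reactants: 8 (S)-enyne
Product: 10 (3R,6E)-3-ethenyl-3,7,11-trimethyldodeca-6,10-dienal
Conditions: RuCpCl(dppm) (cat.), i-PrOH/H2O, 100 °C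
Reagents that add atoms: water, O
Why: The same anti-Markovnikov alkyne hydration applies to the mirror-image enyne, again without touching the quaternary centre.

**Step 9**
Reactants: 9 (S)-aldehyde; 11 tert-butoxybis(dimethylamino)methane
Product: 12 (2Z,3R,6E)-2-[(dimethylamino)methylidene]-3-ethenyl-3,7,11-trimethyldodeca-6,10-dienal
Conditions: 11 (excess), toluene, 80 °C
Reagents that add atoms: none
Why: The aminal ester condenses with the α-methylene of the aldehyde (aminomethylenation with loss of tert-butanol and dimethylamine) to give the push–pull enaminal, and the adjacent quaternary carbon suppresses aldol self-condensation.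

**Step 10**
Reactants: 10 (R)-aldehyde; 11 tert-butoxybis(dimethylamino)methane
Product: 13 (2Z,3S,6E)-2-[(dimethylamino)methylidene]-3-ethenyl-3,7,11-trimethyldodeca-6,10-dienal
Conditions: 11 (excess), toluene, 80 °C
Reagents that add atoms: none
Why: The same aminomethylenation converts the mirror-image aldehyde into the (S)-enaminal.

**Step 11**
Reactants: 14 hydroxyacetone
Product: 15 1-(methoxymethoxy)propan-2-one
Conditions: MOMCl, i-Pr2NEt, CH2Cl2, 0 °C → rt
Reagents that add atoms: chloromethyl methyl ether, COCCl
Why: Alkylation of the primary hydroxyl with chloromethyl methyl ether under a hindered amine base is a standard acetal protection and leaves the ketone untouched.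

**Step 12**
Reactants: 13 (S)-enaminal; 15 1-(methoxymethoxy)propan-2-one
Product: 17 2-(methoxymethoxy)-4-[(3S,6E)-3,7,11-trimethyldodeca-1,6,10-trien-3-yl]phenol, via aminodienone 16 (not isolated)
Conditions: KOtBu, THF, 0 → 60 °C, 15 added slowly; aq. NH4Cl
Reagents that add atoms: none
Why: Base-mediated [3+3] cyclocondensation of a 2-substituted 3-aminoacrolein with a ketone having two enolisable α-carbons joins the O–CH2 and CH3 carbons of 15 to the two equivalent termini of 13 (aldol condensation to 16, then 6π-closure of the trienolate and loss of dimethylamine), which places OMOM ortho and the side chain para to the new hydroxyl and also rehearses step 16 on a simpler ketone.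

**Step 13**
Reactants: 17 ring B phenol
Product: 18 1,2-bis(methoxymethoxy)-4-[(3S,6E)-3,7,11-trimethyldodeca-1,6,10-trien-3-yl]benzene
Conditions: MOMCl, i-Pr2NEt, CH2Cl2, 0 °C → rt
Reagents that add atoms: chloromethyl methyl ether, COCCl
Why: Standard MOM etherification of a phenol turns the hydroxyl into the directing group for the next step and into the final protecting group of the central ring B oxygen.

**Step 14**
Reactants: 18 bis-MOM arene
Product: 21 2,3-bis(methoxymethoxy)-5-[(3S,6E)-3,7,11-trimethyldodeca-1,6,10-trien-3-yl]phenol, via aryllithium 19 (not isolated), via lithium aryltrimethoxyborate 20 (not isolated)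
Conditions: n-BuLi, TMEDA, THF, 0 °C; B(OMe)3, −78 °C → rt; then H2O2 (30 % aq.), 0 °C → rt
Reagents that add atoms: hydrogen peroxide, OO
Why: Directed ortho-metalation followed by borylation and oxidative boron-to-oxygen migration should hydroxylate the only accessible position ortho to an OMOM group, the other being flanked by the quaternary carbon, while isolated olefins are inert to n-BuLi and to basic H2O2.

**Step 15**
Reactants: 21 ring B phenol with free outer hydroxyl; 22 chloroacetone
Product: 23 1-{2,3-bis(methoxymethoxy)-5-[(3S,6E)-3,7,11-trimethyldodeca-1,6,10-trien-3-yl]phenoxy}propan-2-one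
Conditions: K2CO3, KI (cat.), acetone, 50 °C
Reagents that add atoms: none
Why: Williamson etherification of the only free phenol with an activated α-chloroketone under mild carbonate base attaches the three-carbon ketone unit to the future ether oxygen.

**Step 16**
Reactants: 12 (R)-enaminal; 23 ring B aryloxyacetone
Product: 25 2-{2,3-bis(methoxymethoxy)-5-[(3S,6E)-3,7,11-trimethyldodeca-1,6,10-trien-3-yl]phenoxy}-4-[(3R,6E)-3,7,11-trimethyldodeca-1,6,10-trien-3-yl]phenol, via aminodienone 24 (not isolated)
Conditions: KOtBu (3 equiv), THF, 0 → 60 °C, 23 added slowly to 12 and base; aq. NH4Cl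
Reagents that add atoms: none
Why: KOtBu reversibly enolises 23, and the more acidic O–CH2 carbon adds to the formyl carbon of 12 and loses water to give aminodienone 24 (C2–C3 bond). Deprotonation of the methyl group then gives a 1-amino-trienolate whose 6π-electrocyclisation (equivalently a 6-endo Mannich-type attack on the aminomethylene carbon) forms C5–C6 and closes ring A, and loss of dimethylamine with tautomerisation gives the phenoxide. The closest known reaction is the base-mediated [3+3] benzannulation of 2-substituted 3-aminoacroleins or vinamidinium salts with ketones that have two enolisable α-carbons. No stereocentre is created, and the two existing quaternary centres carry no hydrogen and cannot epimerise. The step needs cross-condensation to beat ketone self-condensation and a single regiochemistry: 12 has no enolisable hydrogen and two equivalent termini, so whichever α-carbon reacts first the ketone carbon becomes C4, the aryloxy carbon C3 and the side-chain carbon C1, while self-aldol of 23 is reversible and aromatisation is not.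

**Step 17**
Reactants: 25 bis-MOM diaryl ether
Product: 26 3-{2-hydroxy-5-[(3R,6E)-3,7,11-trimethyldodeca-1,6,10-trien-3-yl]phenoxy}-5-[(3S,6E)-3,7,11-trimethyldodeca-1,6,10-trien-3-yl]benzene-1,2-diol (CNP0296687.1)
Conditions: HCl (aq., cat.), MeOH, 40 °C, under argon
Reagents that add atoms: none
Why: Acid-catalysed acetal exchange with methanol cleaves both aryl MOM ethers under conditions too mild to protonate the isolated trisubstituted and vinyl olefins, and no stereocentre is involved.

**Compound list**
1 | (2E,6E)-farnesol | CC(C)=CCC/C(C)=C/CC/C(C)=C/CO | starting material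
2 | diethyl (2E,6E)-farnesyl phosphate | CC(C)=CCC/C(C)=C/CC/C(C)=C/COP(=O)(OCC)OCC | intermediate
3 | trimethylsilylacetylene | C#C[Si](C)(C)C | starting material
4 | diisobutyl[(trimethylsilyl)ethynyl]aluminium (alkynylalane, stock solution in hexanes) | CC(C)C[Al](CC(C)C)C#C[Si](C)(C)C | intermediate
5 | trimethyl[(3R,6E)-3-ethenyl-3,7,11-trimethyldodeca-6,10-dien-1-yn-1-yl]silane | C=C[C@@](C)(CC/C=C(\C)CCC=C(C)C)C#C[Si](C)(C)C | intermediate
6 | trimethyl[(3S,6E)-3-ethenyl-3,7,11-trimethyldodeca-6,10-dien-1-yn-1-yl]silane | C=C[C@](C)(CC/C=C(\C)CCC=C(C)C)C#C[Si](C)(C)C | intermediate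
7 | (3R,6E)-3-ethenyl-3,7,11-trimethyldodeca-6,10-dien-1-yne | C=C[C@@](C)(CC/C=C(\C)CCC=C(C)C)C#C | intermediate
8 | (3S,6E)-3-ethenyl-3,7,11-trimethyldodeca-6,10-dien-1-yne | C=C[C@](C)(CC/C=C(\C)CCC=C(C)C)C#C | intermediate
9 | (3S,6E)-3-ethenyl-3,7,11-trimethyldodeca-6,10-dienal | C=C[C@@](C)(CC/C=C(\C)CCC=C(C)C)CC=O | intermediate
10 | (3R,6E)-3-ethenyl-3,7,11-trimethyldodeca-6,10-dienal | C=C[C@](C)(CC/C=C(\C)CCC=C(C)C)CC=O | intermediate
11 | tert-butoxybis(dimethylamino)methane | CN(C)C(OC(C)(C)C)N(C)C | starting material
12 | (2Z,3R,6E)-2-[(dimethylamino)methylidene]-3-ethenyl-3,7,11-trimethyldodeca-6,10-dienal ((R)-enaminal) | C=C[C@@](C)(CC/C=C(\C)CCC=C(C)C)C(/C=O)=C/N(C)C | intermediate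
13 | (2Z,3S,6E)-2-[(dimethylamino)methylidene]-3-ethenyl-3,7,11-trimethyldodeca-6,10-dienal ((S)-enaminal) | C=C[C@](C)(CC/C=C(\C)CCC=C(C)C)C(/C=O)=C/N(C)C | intermediate
14 | hydroxyacetone | CC(=O)CO | starting material
15 | 1-(methoxymethoxy)propan-2-one | CC(=O)COCOC | intermediate
16 | 6-(dimethylamino)-3-(methoxymethoxy)-5-[(3S,6E)-3,7,11-trimethyldodeca-1,6,10-trien-3-yl]hexa-3,5-dien-2-one (aminodienone) | C=C[C@](C)(CC/C=C(\C)CCC=C(C)C)C(=CN(C)C)C=C(OCOC)C(C)=O | intermediate (not isolated)
17 | 2-(methoxymethoxy)-4-[(3S,6E)-3,7,11-trimethyldodeca-1,6,10-trien-3-yl]phenol | C=C[C@](C)(CC/C=C(\C)CCC=C(C)C)c1ccc(O)c(OCOC)c1 | intermediate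
18 | 1,2-bis(methoxymethoxy)-4-[(3S,6E)-3,7,11-trimethyldodeca-1,6,10-trien-3-yl]benzene | C=C[C@](C)(CC/C=C(\C)CCC=C(C)C)c1ccc(OCOC)c(OCOC)c1 | intermediate
19 | {2,3-bis(methoxymethoxy)-5-[(3S,6E)-3,7,11-trimethyldodeca-1,6,10-trien-3-yl]phenyl}lithium (aryllithium) | C=C[C@](C)(CC/C=C(\C)CCC=C(C)C)c1cc([Li])c(OCOC)c(OCOC)c1 | intermediate (not isolated)
20 | lithium {2,3-bis(methoxymethoxy)-5-[(3S,6E)-3,7,11-trimethyldodeca-1,6,10-trien-3-yl]phenyl}trimethoxyborate | C=C[C@](C)(CC/C=C(\C)CCC=C(C)C)c1cc([B-](OC)(OC)OC)c(OCOC)c(OCOC)c1.[Li+] | intermediate (not isolated)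
21 | 2,3-bis(methoxymethoxy)-5-[(3S,6E)-3,7,11-trimethyldodeca-1,6,10-trien-3-yl]phenol | C=C[C@](C)(CC/C=C(\C)CCC=C(C)C)c1cc(O)c(OCOC)c(OCOC)c1 | intermediate
22 | chloroacetone | CC(=O)CCl | starting material
23 | 1-{2,3-bis(methoxymethoxy)-5-[(3S,6E)-3,7,11-trimethyldodeca-1,6,10-trien-3-yl]phenoxy}propan-2-one | C=C[C@](C)(CC/C=C(\C)CCC=C(C)C)c1cc(OCC(C)=O)c(OCOC)c(OCOC)c1 | intermediate
24 | 3-{2,3-bis(methoxymethoxy)-5-[(3S,6E)-3,7,11-trimethyldodeca-1,6,10-trien-3-yl]phenoxy}-6-(dimethylamino)-5-[(3R,6E)-3,7,11-trimethyldodeca-1,6,10-trien-3-yl]hexa-3,5-dien-2-one (aminodienone) | C=C[C@@](C)(CC/C=C(\C)CCC=C(C)C)C(=CN(C)C)C=C(Oc1cc(cc(OCOC)c1OCOC)[C@](C)(C=C)CC/C=C(\C)CCC=C(C)C)C(C)=O | intermediate (not isolated)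
25 | 2-{2,3-bis(methoxymethoxy)-5-[(3S,6E)-3,7,11-trimethyldodeca-1,6,10-trien-3-yl]phenoxy}-4-[(3R,6E)-3,7,11-trimethyldodeca-1,6,10-trien-3-yl]phenol | C=C[C@@](C)(CC/C=C(\C)CCC=C(C)C)c1ccc(O)c(Oc2cc([C@](C)(C=C)CC/C=C(\C)CCC=C(C)C)cc(OCOC)c2OCOC)c1 | intermediate
26 | 3-{2-hydroxy-5-[(3R,6E)-3,7,11-trimethyldodeca-1,6,10-trien-3-yl]phenoxy}-5-[(3S,6E)-3,7,11-trimethyldodeca-1,6,10-trien-3-yl]benzene-1,2-diol | C=C[C@@](C)(CC/C=C(\C)CCC=C(C)C)c1ccc(O)c(Oc2cc([C@](C)(C=C)CC/C=C(\C)CCC=C(C)C)cc(O)c2O)c1 | target

**Step count**
Total: 17 steps. Longest linear sequence: 11 steps (steps 1, 4, 6, 8, 10, 12, 13, 14, 15, 16, 17).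

**Steps most likely to fail**

Step 16. The first condensation at the amide-like formyl group next to the quaternary carbon may be so slow that reversible self-condensation and base-induced decay of the ketone consume 23 before ring A closes. The fallback raises the electrophilicity of the three-carbon partner. Starting from 12, condensation with dimethylammonium tetrafluoroborate (EtOH, molecular sieves, 50 °C) should give the 2-substituted 1,1,5,5-tetramethylvinamidinium tetrafluoroborate F1. The known KOtBu-mediated phenol annulation of vinamidinium salts with ketones, applied to 23 in THF, would form the same two ring bonds and rejoin the route at 25.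

Step 3 (and its mirror image, step 4). Transfer of the silyl-substituted alkynyl group may proceed with insufficient facial selectivity, or with competing direct SN2 substitution or isobutyl transfer, so that both series would be of low optical purity. Because the target needs both antipodes of one building block, a racemic route with late resolution wastes no material. Starting from 1, vinyl transfer from ethyl vinyl ether (Pd(OAc)2, 1,10-phenanthroline, cat.) should give (2E,6E)-farnesyl vinyl ether F2. Thermal Claisen rearrangement (toluene, 140 °C) gives racemic 3-ethenyl-3,7,11-trimethyldodeca-6,10-dienal F3, and condensation with 11 gives the racemic enaminal F4. Preparative chromatography of F4 on a chiral stationary phase would deliver 12 and 13, where the route is rejoined; steps 1 to 10 are then not needed.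

Step 7 (and its mirror image, step 8). Vinylidene formation at an alkyne flanked by a quaternary carbon may be slow, so that catalyst decay or Markovnikov hydration to the methyl ketone competes. Starting from 7, Cp2ZrHCl-catalysed hydroboration with pinacolborane (CH2Cl2, rt), which is selective for terminal alkynes over olefins, should give the (E)-alkenylboronate F5. Oxidation of its C–B bond with NaBO3·4H2O (THF/H2O) gives the enol and hence aldehyde 9. The mirror-image alkyne 8 would be taken through boronate F6 to 10 in the same way.

**Further compounds**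
F1 | step 16 | N-{(3R,6E)-2-[(dimethylamino)methylidene]-3-ethenyl-3,7,11-trimethyldodeca-6,10-dien-1-ylidene}-N-methylmethanaminium tetrafluoroborate (vinamidinium salt) | C=C[C@@](C)(CC/C=C(\C)CCC=C(C)C)C(C=[N+](C)C)=CN(C)C.F[B-](F)(F)F
F2 | step 3 | (2E,6E)-farnesyl vinyl ether | CC(C)=CCC/C(C)=C/CC/C(C)=C/COC=C
F3 | step 3 | racemic (6E)-3-ethenyl-3,7,11-trimethyldodeca-6,10-dienal | C=CC(C)(CC/C=C(\C)CCC=C(C)C)CC=O
F4 | step 3 | racemic (2Z,6E)-2-[(dimethylamino)methylidene]-3-ethenyl-3,7,11-trimethyldodeca-6,10-dienal | C=CC(C)(CC/C=C(\C)CCC=C(C)C)C(/C=O)=C/N(C)C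
F5 | step 7 | 2-[(1E,3R,6E)-3-ethenyl-3,7,11-trimethyldodeca-1,6,10-trien-1-yl]-4,4,5,5-tetramethyl-1,3,2-dioxaborolane | C=C[C@@](C)(CC/C=C(\C)CCC=C(C)C)/C=C/B1OC(C)(C)C(C)(C)O1
F6 | step 7 | 2-[(1E,3S,6E)-3-ethenyl-3,7,11-trimethyldodeca-1,6,10-trien-1-yl]-4,4,5,5-tetramethyl-1,3,2-dioxaborolane | C=C[C@](C)(CC/C=C(\C)CCC=C(C)C)/C=C/B1OC(C)(C)C(C)(C)O1
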